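**Plan**
- Cuts: formate C–O; the C2 methylidene (from a C2 ketone); the CH2–pyranone bond (4-hydroxy-2-pyranone added to a 1-methylidene-2-ketone); the side chain between its C1 and C2 (olefination of a formyl group on C5).
- Ring A (C4a, C5, C6, C7, C8, C8a) then shows an aldol array: C6–O beside the quaternary C5 that carries a formyl branch. This is the retron of a semipinacol shift, so ring A is made by contraction of a cycloheptene oxide in which the formyl carbon is a ring carbinol between C5 and C4a.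
- Forward order: ring B from 3-ethoxycyclohexenone (aldol, Stork–Danheiser, cuprate); seven-membered ring by metathesis; epoxide; contraction to ring A; side chain; pyranone; methylidene; formate.
- Stereochemistry: syn aldol plus Sharpless kinetic resolution fix C4a absolutely; C8a by cuprate addition anti to the C4a substituent; epoxide anti to the silyloxy group; C5 and C6 by the stereospecific shift; C1 by protonation on the convex face.

Key step: step 8

Remark: the SMILES encodes a cis-fused decalin (H at C4a and CH3 at C8a on the same face), (1S,4aR,5R,6S,8aS); the route is laid out for exactly that configuration. Locants are those of the systematic names in the compound list.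

**Step 1**
Reactants: 1 3-ethoxycyclohex-2-en-1-one; 2 methacrolein
Product: 5 rac-(6S)-3-ethoxy-6-[(1S)-1-hydroxy-2-methylprop-2-en-1-yl]cyclohex-2-en-1-one, via lithium dienolate 3 (not isolated), via titanium enolate 4 (not isolated)
Conditions: LiN(iPr)2, THF, −78 °C; ClTi(OiPr)3, −78 to −40 °C; 2, −78 °C; aq NH4Cl; chromatography to remove the anti isomer
Reagents that add atoms: none
Why: Kinetic deprotonation of the vinylogous ester at C6, transmetalation to the triisopropoxytitanium enolate and aldol addition to the enal; titanium enolates of cyclic ketones give the syn aldol whatever the (here fixed) enolate geometry, so C6 and the carbinol carbon should arise mainly syn, as a racemate.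

**Step 2**
Reactants: 5 racemic syn aldol
Product: 6 (6S)-3-ethoxy-6-[(1S)-1-hydroxy-2-methylprop-2-en-1-yl]cyclohex-2-en-1-one
Conditions: Ti(OiPr)4 (0.1 equiv), D-(−)-diisopropyl tartrate (0.15 equiv), t-BuOOH (0.6 equiv), 4 Å sieves, CH2Cl2, −20 °C; stopped a little past half conversion
Reagents that add atoms: none
Why: Sharpless kinetic resolution of the secondary allylic alcohol: with the D-(−)-tartrate ligand the enantiomer with the (1′R) carbinol is epoxidised much faster at its isopropenyl group, so the (6S,1′S) enantiomer should be recovered, which fixes the absolute configuration of the route.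

**Step 3**
Reactants: 6 resolved aldol
Product: 7 (6S)-6-[(1S)-1-{[tert-butyl(dimethyl)silyl]oxy}-2-methylprop-2-en-1-yl]-3-ethoxycyclohex-2-en-1-one
Conditions: TBSOTf, 2,6-lutidine, CH2Cl2, −78 to 0 °C
Reagents that add atoms: tert-butyldimethylsilyl triflate, CC(C)(C)[Si](C)(C)OS(=O)(=O)C(F)(F)F
Why: Silyl ether formation with a silyl triflate and a hindered base, no stereocentre touched; the silyl ether later steers the epoxidation, drives the key shift and ends as the protecting group of the ring A hydroxyl.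

**Step 4**
Reactants: 7 silyl ether
Product: 9 (4R)-3-(but-3-en-1-yl)-4-[(1S)-1-{[tert-butyl(dimethyl)silyl]oxy}-2-methylprop-2-en-1-yl]cyclohex-2-en-1-one, via tertiary carbinol 8 (not isolated)
Conditions: CH2=CHCH2CH2MgBr, THF, −78 to 0 °C; then 1 M HCl, 0 °C
Reagents that add atoms: but-3-en-1-ylmagnesium bromide, C=CCC[Mg]Br
Why: Stork–Danheiser alkylative carbonyl transposition: 1,2-addition to the vinylogous ester carbonyl, then acid hydrolysis of the enol ether and loss of water give the 3-substituted enone; the ring stereocentre becomes C4 (γ to the new carbonyl) and is not touched.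

**Step 5**
Reactants: 9 enone
Product: 11 (3R,4R)-3-(but-3-en-1-yl)-4-[(1S)-1-{[tert-butyl(dimethyl)silyl]oxy}-2-methylprop-2-en-1-yl]-3-methylcyclohex-1-en-1-yl trifluoromethanesulfonate, via lithium enolate 10 (not isolated)
Conditions: Me2CuLi (from MeLi, CuI), Et2O, −40 to 0 °C; then Comins' reagent, THF, −78 to 0 °C
Reagents that add atoms: lithium dimethylcuprate, [Li+].C[Cu-]C; N-(5-chloropyridin-2-yl)-1,1,1-trifluoro-N-(trifluoromethanesulfonyl)methanesulfonamide (Comins' reagent), FC(F)(F)S(=O)(=O)N(c1ccc(Cl)cn1)S(=O)(=O)C(F)(F)F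
Why: Conjugate addition of the Gilman cuprate anti to the bulky C4 substituent sets the quaternary centre with methyl trans to the silyloxyallyl group (butenyl cis to it, as ring closure needs), and O-triflation of the regiodefined enolate stores the ketone as an enol triflate that remembers the C2 side of the carbonyl.

**Step 6**
Reactants: 11 triene triflate
Product: 12 (4aR,9S,9aR)-9-{[tert-butyl(dimethyl)silyl]oxy}-4a,8-dimethyl-2,4a,5,6,9,9a-hexahydro-1H-benzo[7]annulen-3-yl trifluoromethanesulfonate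
Conditions: second-generation Grubbs catalyst (5 mol%), toluene (0.005 M), 80 °C
Reagents that add atoms: none
Why: Ring-closing olefin metathesis of the monosubstituted butenyl alkene onto the 1,1-disubstituted isopropenyl alkene gives the trisubstituted cycloheptene; the two arms are cis and the electron-poor enol triflate alkene does not take part.

**Step 7**
Reactants: 12 bicyclic alkene
Product: 13 (4aR,7S,8S,9S,9aR)-9-{[tert-butyl(dimethyl)silyl]oxy}-7,8-epoxy-4a,8-dimethyl-2,4a,5,6,7,8,9,9a-octahydro-1H-benzo[7]annulen-3-yl trifluoromethanesulfonate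
Conditions: mCPBA, NaHCO3, CH2Cl2, 0 °C
Reagents that add atoms: 3-chloroperbenzoic acid, OOC(=O)c1cccc(Cl)c1
Why: Prilezhaev epoxidation of the only electron-rich alkene; the peracid approaches anti to the adjacent bulky allylic silyloxy group, which should give the trans epoxy silyl ether (7S,8S).

**Step 8**
Reactants: 13 trans epoxy silyl ether
Product: 14 (4aR,7S,8R,8aR)-7-{[tert-butyl(dimethyl)silyl]oxy}-8-formyl-4a,8-dimethyl-1,2,4a,5,6,7,8,8a-octahydronaphthalen-3-yl trifluoromethanesulfonate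
Conditions: TBSOTf (0.2 equiv), 2,6-di-tert-butyl-4-methylpyridine (0.3 equiv), 4 Å sieves, CH2Cl2, −78 to −40 °C
Reagents that add atoms: none
Why: TBSOTf silylates the epoxide oxygen; as the C8–O bond of the tertiary epoxide carbon ionises, the ring-fusion carbon C9a, antiperiplanar to that bond, migrates from the carbinol carbon C9 to C8 with inversion, the silyloxy lone pair turning C9 into an O-silyl oxocarbenium ion that hands its silyl group to triflate and so to the next epoxide. The closest known reaction type is the semipinacol rearrangement of 2,3-epoxy alcohol silyl ethers under silyl triflate promotion (the non-aldol aldol process) and its ring-contracting version in cyclic epoxy alcohols. No ring is closed by cyclisation: the six-membered ring A results from the 1,2-shift, which expels C9 from the seven-membered ring as the formyl carbon. The quaternary carbon is fixed by the epoxide configuration through inversion, the silyloxy carbon of ring A keeps the epoxide oxygen with retention, and the migrating carbon keeps its configuration. The step needs ring-bond migration to win over hydride shifts from C9 and from C7; in the trans epoxy silyl ether the C9–H bond is syn-clinal to the breaking C–O bond in every attainable ring conformation, so only the ring bond can become antiperiplanar, and the oxygen lone pair at C9 makes this shift faster than the hydride shift from C7.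

**Step 9**
Reactants: 14 aldehyde
Product: 15 (4aR,7S,8R,8aR)-7-{[tert-butyl(dimethyl)silyl]oxy}-4a,8-dimethyl-8-[(1E)-3-oxobut-1-en-1-yl]-1,2,4a,5,6,7,8,8a-octahydronaphthalen-3-yl trifluoromethanesulfonate
Conditions: (MeO)2P(O)CH2COCH3, NaH, THF, 0 to 50 °C
Reagents that add atoms: dimethyl (2-oxopropyl)phosphonate, COP(=O)(CC(C)=O)OC
Why: Horner–Wadsworth–Emmons olefination of the non-enolisable α-quaternary aldehyde gives the E enone; the silylated β-oxygen blocks retro-aldol cleavage.

**Step 10**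
Reactants: 15 enone
Product: 16 (4aR,7S,8R,8aR)-7-{[tert-butyl(dimethyl)silyl]oxy}-4a,8-dimethyl-8-(3-oxobutyl)-1,2,4a,5,6,7,8,8a-octahydronaphthalen-3-yl trifluoromethanesulfonate
Conditions: H2 (1 atm), RhCl(PPh3)3 (5 mol%), benzene, rt
Reagents that add atoms: none
Why: Homogeneous hydrogenation with Wilkinson's catalyst reduces the unhindered disubstituted alkene and leaves the trisubstituted enol triflate alone.

**Step 11**
Reactants: 16 methyl ketone
Product: 17 (4aR,7S,8R,8aR)-7-{[tert-butyl(dimethyl)silyl]oxy}-8-(3-hydroxy-3-methylbutyl)-4a,8-dimethyl-1,2,4a,5,6,7,8,8a-octahydronaphthalen-3-yl trifluoromethanesulfonate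
Conditions: MeMgBr, THF, −78 °C; aq NH4Cl
Reagents that add atoms: methylmagnesium bromide, C[Mg]Br
Why: Grignard 1,2-addition to the methyl ketone gives the tertiary alcohol; an enol triflate does not react with a Grignard reagent without a transition-metal catalyst.

**Step 12**
Reactants: 17 triflate alcohol
Product: 19 (4aR,5R,6S,8aR)-6-{[tert-butyl(dimethyl)silyl]oxy}-1-[(dimethylamino)methyl]-5-(3-hydroxy-3-methylbutyl)-5,8a-dimethyloctahydronaphthalen-2(1H)-one, via dilithium enolate alkoxide 18 (not isolated)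
Conditions: MeLi (3.5 equiv), THF, −78 to 0 °C; then CH2=NMe2+ I−, −78 °C to rt
Reagents that add atoms: N,N-dimethylmethyleneiminium iodide (Eschenmoser's salt), C=[N+](C)C.[I-]
Why: Methyllithium deprotonates the alcohol and then attacks the sulfur of the enol triflate (S–O cleavage), releasing the lithium enolate on the C1 side only, the side direct deprotonation of the ketone would not choose; the Mannich reaction with Eschenmoser's salt then places the aminomethyl group at C1, whose configuration is of no concern because C1 becomes trigonal in step 14.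

**Step 13**
Reactants: 20 methyl acetoacetate; 21 malonyl dichloride
Product: 22 methyl 4-hydroxy-2-methyl-6-oxo-6H-pyran-3-carboxylate
Conditions: CH2Cl2, rt then reflux, HCl swept out with N2
Reagents that add atoms: none
Why: C-Acylation of the β-keto ester by one acyl chloride group and O-acylation of its enol by the other (lactonisation) give the 4-hydroxy-2-pyranone, the known pyranone synthesis from malonyl dichloride and 1,3-dicarbonyl compounds.

**Step 14**
Reactants: 19 Mannich base; 22 pyranone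
Product: 24 methyl 5-{[(1R,4aR,5R,6S,8aR)-6-{[tert-butyl(dimethyl)silyl]oxy}-5-(3-hydroxy-3-methylbutyl)-5,8a-dimethyl-2-oxodecahydronaphthalen-1-yl]methyl}-4-hydroxy-2-methyl-6-oxo-6H-pyran-3-carboxylate, via enone 23 (not isolated)
Conditions: 1,4-dioxane, 90 °C
Reagents that add atoms: none
Why: The Mannich base is a latent enone that loses dimethylamine on heating with the acidic pyranone, which then adds through its nucleophilic C5–H carbon (Michael addition, as in the alkylation of 4-hydroxycoumarins by Mannich bases); the enol is protonated at C1 from the convex face of the cis-decalin, away from ring A, which should place the pyranonylmethyl group trans to the angular methyl (the ketone may rest as its cyclic hemiketal with the pyranone hydroxyl).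

**Step 15**
Reactants: 24 hydroxypyranone
Product: 25 methyl 5-{[(1R,4aR,5R,6S,8aR)-6-{[tert-butyl(dimethyl)silyl]oxy}-5-(3-hydroxy-3-methylbutyl)-5,8a-dimethyl-2-oxodecahydronaphthalen-1-yl]methyl}-6-methoxy-2-methyl-4-oxo-4H-pyran-3-carboxylate
Conditions: MeOTf, CH2Cl2, 0 °C to rt; aq NaHCO3
Reagents that add atoms: methyl triflate, COS(=O)(=O)C(F)(F)F
Why: O-Methylation of the neutral 4-hydroxy-2-pyranone by the hard alkylating agent occurs at the lactone carbonyl oxygen and loss of the 4-OH proton gives the 2-methoxy-4-pyranone; the 4-hydroxyl is hydrogen-bonded to the neighbouring ester and flanked on both sides, and the tertiary alcohol is not methylated without base.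

**Step 16**
Reactants: 25 ketone
Product: 26 methyl 5-{[(1S,4aR,5R,6S,8aS)-6-{[tert-butyl(dimethyl)silyl]oxy}-5-(3-hydroxy-3-methylbutyl)-5,8a-dimethyl-2-methylidenedecahydronaphthalen-1-yl]methyl}-6-methoxy-2-methyl-4-oxo-4H-pyran-3-carboxylate
Conditions: Zn, CH2Br2, TiCl4, THF/CH2Cl2, 0 °C to rt
Reagents that add atoms: dibromomethane, BrCBr
Why: Takai–Lombardo methylenation is non-basic, so the hindered ketone is converted without epimerising C1, and the ester and the pyranone carbonyl (a vinylogous ester) are left.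

**Step 17**
Reactants: 26 tertiary alcohol
Product: 27 methyl 5-{[(1S,4aR,5R,6S,8aS)-6-{[tert-butyl(dimethyl)silyl]oxy}-5-[3-(formyloxy)-3-methylbutyl]-5,8a-dimethyl-2-methylidenedecahydronaphthalen-1-yl]methyl}-6-methoxy-2-methyl-4-oxo-4H-pyran-3-carboxylate
Conditions: HCO2Ac, pyridine, DMAP (cat.), CH2Cl2, 0 °C to rt
Reagents that add atoms: acetic formic anhydride, CC(=O)OC=O
Why: Formylation of the tertiary alcohol with the mixed anhydride, which transfers the formyl group selectively; the only other hydroxyl is still silylated.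

**Step 18**
Reactants: 27 silyl ether
Product: 28 methyl 5-{[(1S,4aR,5R,6S,8aS)-5-[3-(formyloxy)-3-methylbutyl]-6-hydroxy-5,8a-dimethyl-2-methylidenedecahydronaphthalen-1-yl]methyl}-6-methoxy-2-methyl-4-oxo-4H-pyran-3-carboxylate (target)
Conditions: HF·pyridine, THF/pyridine, 0 °C to rt
Reagents that add atoms: none
Why: Fluoride cleavage of the hindered secondary silyl ether under buffered acidic conditions that the formate, the exocyclic alkene and the methoxypyranone should tolerate.

**Compound list**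
1 | 3-ethoxycyclohex-2-en-1-one | CCOC1=CC(=O)CCC1 | starting material
2 | methacrolein (2-methylprop-2-enal) | CC(=C)C=O | starting material
3 | lithium 5-ethoxycyclohexa-1,5-dien-1-olate | [Li+].CCOC1=CC([O-])=CCC1 | intermediate (not isolated)
4 | [(5-ethoxycyclohexa-1,5-dien-1-yl)oxy]tri(propan-2-yloxy)titanium | CCOC1=CC(O[Ti](OC(C)C)(OC(C)C)OC(C)C)=CCC1 | intermediate (not isolated)
5 | rac-(6S)-3-ethoxy-6-[(1S)-1-hydroxy-2-methylprop-2-en-1-yl]cyclohex-2-en-1-one (syn aldol, racemate; the SMILES shows the enantiomer carried on) | CCOC1=CC(=O)[C@H]([C@H](O)C(C)=C)CC1 | intermediate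
6 | (6S)-3-ethoxy-6-[(1S)-1-hydroxy-2-methylprop-2-en-1-yl]cyclohex-2-en-1-one (single enantiomer) | CCOC1=CC(=O)[C@H]([C@H](O)C(C)=C)CC1 | intermediate
7 | (6S)-6-[(1S)-1-{[tert-butyl(dimethyl)silyl]oxy}-2-methylprop-2-en-1-yl]-3-ethoxycyclohex-2-en-1-one | CCOC1=CC(=O)[C@H]([C@H](O[Si](C)(C)C(C)(C)C)C(C)=C)CC1 | intermediate
8 | (6S)-1-(but-3-en-1-yl)-6-[(1S)-1-{[tert-butyl(dimethyl)silyl]oxy}-2-methylprop-2-en-1-yl]-3-ethoxycyclohex-2-en-1-ol (as its magnesium alkoxide, both C1 epimers) | CCOC1=CC(O)(CCC=C)[C@H]([C@H](O[Si](C)(C)C(C)(C)C)C(C)=C)CC1 | intermediate (not isolated)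
9 | (4R)-3-(but-3-en-1-yl)-4-[(1S)-1-{[tert-butyl(dimethyl)silyl]oxy}-2-methylprop-2-en-1-yl]cyclohex-2-en-1-one | O=C1C=C(CCC=C)[C@H]([C@H](O[Si](C)(C)C(C)(C)C)C(C)=C)CC1 | intermediate
10 | lithium (3R,4R)-3-(but-3-en-1-yl)-4-[(1S)-1-{[tert-butyl(dimethyl)silyl]oxy}-2-methylprop-2-en-1-yl]-3-methylcyclohex-1-en-1-olate | [Li+].[O-]C1=C[C@](C)(CCC=C)[C@H]([C@H](O[Si](C)(C)C(C)(C)C)C(C)=C)CC1 | intermediate (not isolated)
11 | (3R,4R)-3-(but-3-en-1-yl)-4-[(1S)-1-{[tert-butyl(dimethyl)silyl]oxy}-2-methylprop-2-en-1-yl]-3-methylcyclohex-1-en-1-yl trifluoromethanesulfonate | FC(F)(F)S(=O)(=O)OC1=C[C@](C)(CCC=C)[C@H]([C@H](O[Si](C)(C)C(C)(C)C)C(C)=C)CC1 | intermediate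
12 | (4aR,9S,9aR)-9-{[tert-butyl(dimethyl)silyl]oxy}-4a,8-dimethyl-2,4a,5,6,9,9a-hexahydro-1H-benzo[7]annulen-3-yl trifluoromethanesulfonate | FC(F)(F)S(=O)(=O)OC1=C[C@]2(C)CCC=C(C)[C@@H](O[Si](C)(C)C(C)(C)C)[C@@H]2CC1 | intermediate
13 | (4aR,7S,8S,9S,9aR)-9-{[tert-butyl(dimethyl)silyl]oxy}-7,8-epoxy-4a,8-dimethyl-2,4a,5,6,7,8,9,9a-octahydro-1H-benzo[7]annulen-3-yl trifluoromethanesulfonate | FC(F)(F)S(=O)(=O)OC1=C[C@]2(C)CC[C@@H]3O[C@]3(C)[C@@H](O[Si](C)(C)C(C)(C)C)[C@@H]2CC1 | intermediate
14 | (4aR,7S,8R,8aR)-7-{[tert-butyl(dimethyl)silyl]oxy}-8-formyl-4a,8-dimethyl-1,2,4a,5,6,7,8,8a-octahydronaphthalen-3-yl trifluoromethanesulfonate | FC(F)(F)S(=O)(=O)OC1=C[C@]2(C)CC[C@H](O[Si](C)(C)C(C)(C)C)[C@](C)(C=O)[C@@H]2CC1 | intermediate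
15 | (4aR,7S,8R,8aR)-7-{[tert-butyl(dimethyl)silyl]oxy}-4a,8-dimethyl-8-[(1E)-3-oxobut-1-en-1-yl]-1,2,4a,5,6,7,8,8a-octahydronaphthalen-3-yl trifluoromethanesulfonate | FC(F)(F)S(=O)(=O)OC1=C[C@]2(C)CC[C@H](O[Si](C)(C)C(C)(C)C)[C@](C)(/C=C/C(C)=O)[C@@H]2CC1 | intermediate
16 | (4aR,7S,8R,8aR)-7-{[tert-butyl(dimethyl)silyl]oxy}-4a,8-dimethyl-8-(3-oxobutyl)-1,2,4a,5,6,7,8,8a-octahydronaphthalen-3-yl trifluoromethanesulfonate | FC(F)(F)S(=O)(=O)OC1=C[C@]2(C)CC[C@H](O[Si](C)(C)C(C)(C)C)[C@](C)(CCC(C)=O)[C@@H]2CC1 | intermediate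
17 | (4aR,7S,8R,8aR)-7-{[tert-butyl(dimethyl)silyl]oxy}-8-(3-hydroxy-3-methylbutyl)-4a,8-dimethyl-1,2,4a,5,6,7,8,8a-octahydronaphthalen-3-yl trifluoromethanesulfonate | FC(F)(F)S(=O)(=O)OC1=C[C@]2(C)CC[C@H](O[Si](C)(C)C(C)(C)C)[C@](C)(CCC(C)(C)O)[C@@H]2CC1 | intermediate
18 | dilithium salt of the C3 enolate and side-chain alkoxide derived from 17 | [Li+].[Li+].[O-]C1=C[C@]2(C)CC[C@H](O[Si](C)(C)C(C)(C)C)[C@](C)(CCC(C)(C)[O-])[C@@H]2CC1 | intermediate (not isolated)
19 | (4aR,5R,6S,8aR)-6-{[tert-butyl(dimethyl)silyl]oxy}-1-[(dimethylamino)methyl]-5-(3-hydroxy-3-methylbutyl)-5,8a-dimethyloctahydronaphthalen-2(1H)-one (C1 epimers) | CN(C)CC1C(=O)CC[C@H]2[C@@](C)(CCC(C)(C)O)[C@@H](O[Si](C)(C)C(C)(C)C)CC[C@@]12C | intermediate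
20 | methyl acetoacetate | COC(=O)CC(C)=O | starting material
21 | malonyl dichloride | ClC(=O)CC(Cl)=O | starting material
22 | methyl 4-hydroxy-2-methyl-6-oxo-6H-pyran-3-carboxylate | COC(=O)c1c(C)oc(=O)cc1O | intermediate
23 | (4aR,5R,6S,8aR)-6-{[tert-butyl(dimethyl)silyl]oxy}-5-(3-hydroxy-3-methylbutyl)-5,8a-dimethyl-1-methylideneoctahydronaphthalen-2(1H)-one | C=C1C(=O)CC[C@H]2[C@@](C)(CCC(C)(C)O)[C@@H](O[Si](C)(C)C(C)(C)C)CC[C@@]12C | intermediate (not isolated)
24 | methyl 5-{[(1R,4aR,5R,6S,8aR)-6-{[tert-butyl(dimethyl)silyl]oxy}-5-(3-hydroxy-3-methylbutyl)-5,8a-dimethyl-2-oxodecahydronaphthalen-1-yl]methyl}-4-hydroxy-2-methyl-6-oxo-6H-pyran-3-carboxylate | O=C1CC[C@H]2[C@@](C)(CCC(C)(C)O)[C@@H](O[Si](C)(C)C(C)(C)C)CC[C@@]2(C)[C@H]1Cc1c(O)c(C(=O)OC)c(C)oc1=O | intermediate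
25 | methyl 5-{[(1R,4aR,5R,6S,8aR)-6-{[tert-butyl(dimethyl)silyl]oxy}-5-(3-hydroxy-3-methylbutyl)-5,8a-dimethyl-2-oxodecahydronaphthalen-1-yl]methyl}-6-methoxy-2-methyl-4-oxo-4H-pyran-3-carboxylate | O=C1CC[C@H]2[C@@](C)(CCC(C)(C)O)[C@@H](O[Si](C)(C)C(C)(C)C)CC[C@@]2(C)[C@H]1Cc1c(OC)oc(C)c(C(=O)OC)c1=O | intermediate
26 | methyl 5-{[(1S,4aR,5R,6S,8aS)-6-{[tert-butyl(dimethyl)silyl]oxy}-5-(3-hydroxy-3-methylbutyl)-5,8a-dimethyl-2-methylidenedecahydronaphthalen-1-yl]methyl}-6-methoxy-2-methyl-4-oxo-4H-pyran-3-carboxylate | C=C1CC[C@H]2[C@@](C)(CCC(C)(C)O)[C@@H](O[Si](C)(C)C(C)(C)C)CC[C@@]2(C)[C@H]1Cc1c(OC)oc(C)c(C(=O)OC)c1=O | intermediate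
27 | methyl 5-{[(1S,4aR,5R,6S,8aS)-6-{[tert-butyl(dimethyl)silyl]oxy}-5-[3-(formyloxy)-3-methylbutyl]-5,8a-dimethyl-2-methylidenedecahydronaphthalen-1-yl]methyl}-6-methoxy-2-methyl-4-oxo-4H-pyran-3-carboxylate | C=C1CC[C@H]2[C@@](C)(CCC(C)(C)OC=O)[C@@H](O[Si](C)(C)C(C)(C)C)CC[C@@]2(C)[C@H]1Cc1c(OC)oc(C)c(C(=O)OC)c1=O | intermediate
28 | methyl 5-{[(1S,4aR,5R,6S,8aS)-5-[3-(formyloxy)-3-methylbutyl]-6-hydroxy-5,8a-dimethyl-2-methylidenedecahydronaphthalen-1-yl]methyl}-6-methoxy-2-methyl-4-oxo-4H-pyran-3-carboxylate | C=C1CC[C@H]2[C@@](C)(CCC(C)(C)OC=O)[C@@H](O)CC[C@@]2(C)[C@H]1Cc1c(OC)oc(C)c(C(=O)OC)c1=O | target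

**Totals**
Total steps: 18. Longest linear sequence: 17 (steps 1–12 and 14–18; step 13 makes the pyranone).

**Steps most likely to fail**

Step 8. The epoxide may ionise ahead of migration, so that proton loss from the cation or loss of the silyl group overtakes the concerted shift. The fallback sets out from 13 and drives the shift from the oxyanion side. Buffered fluoride (TBAF, AcOH) should free the trans epoxy alcohol F1. Al(OiPr)3 in i-PrOH should then bring about the semipinacol ring contraction in tandem with Meerwein–Ponndorf–Verley reduction, the aluminium alkoxide pushing the ring bond over and the aldehyde being reduced as it forms, to give the 1,3-diol F2. Selective oxidation of the primary alcohol (TEMPO, PhI(OAc)2) should give the hydroxy aldehyde F3, and TBSOTf with 2,6-lutidine returns to the route at 14.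

Step 12. Methyllithium may attack elsewhere, the acidic methyl sulfone by-product may quench the enolate by proton transfer, or the Mannich reaction may be slow at the neopentyl carbon. The fallback sets out from 17 and avoids organolithium chemistry. Miyaura borylation of the enol triflate (B2pin2, PdCl2(PPh3)2, PPh3, KOPh, toluene, 50 °C) should give the alkenyl boronate F4. Oxidation with anhydrous Me3NO should turn it into the enol borate F5, a boron enolate of the same regiochemistry, which is trapped in the same flask with Eschenmoser's salt; the route is rejoined at 19.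

Step 14. The liberated enone may dimerise, and the conjugate addition is reversible, so the C1 configuration set by protonation may erode; O-alkylation of the pyranone is a further drain. The fallback sets out from 19 and joins the pyranone by cross-coupling. Methylation (MeI) and mild base (NaHCO3) should give the enone 23, now isolated. Conjugate borylation (CuCl, NaOt-Bu, Xantphos, B2pin2, MeOH, THF, −20 °C), with irreversible protonation on the convex face, should give the β-boryl ketone F6. Takai–Lombardo methylenation should give the alkyl boronate F7, in which C1 can no longer epimerise. The partner is made from 22 by O-methylation (MeOTf) to the methoxypyranone F8 and bromination (NBS) to the bromopyranone F9. Suzuki–Miyaura coupling of F7 with F9 (Pd(OAc)2, RuPhos, K3PO4, toluene/water, 90 °C) comes back to the route at 26.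

**Further compounds**
F1 | step 8 | (4aR,7S,8R,9S,9aR)-7,8-epoxy-9-hydroxy-4a,8-dimethyl-2,4a,5,6,7,8,9,9a-octahydro-1H-benzo[7]annulen-3-yl trifluoromethanesulfonate | FC(F)(F)S(=O)(=O)OC1=C[C@]2(C)CC[C@@H]3O[C@]3(C)[C@@H](O)[C@@H]2CC1
F2 | step 8 | (4aR,7S,8S,8aR)-7-hydroxy-8-(hydroxymethyl)-4a,8-dimethyl-1,2,4a,5,6,7,8,8a-octahydronaphthalen-3-yl trifluoromethanesulfonate | FC(F)(F)S(=O)(=O)OC1=C[C@]2(C)CC[C@H](O)[C@](C)(CO)[C@@H]2CC1
F3 | step 8 | (4aR,7S,8R,8aR)-8-formyl-7-hydroxy-4a,8-dimethyl-1,2,4a,5,6,7,8,8a-octahydronaphthalen-3-yl trifluoromethanesulfonate | FC(F)(F)S(=O)(=O)OC1=C[C@]2(C)CC[C@H](O)[C@](C)(C=O)[C@@H]2CC1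
F4 | step 12 | 2-[(4aS,7S,8R,8aR)-7-{[tert-butyl(dimethyl)silyl]oxy}-8-(3-hydroxy-3-methylbutyl)-4a,8-dimethyl-1,2,4a,5,6,7,8,8a-octahydronaphthalen-3-yl]-4,4,5,5-tetramethyl-1,3,2-dioxaborolane | CC1(C)OB(OC1(C)C)C1=C[C@]2(C)CC[C@H](O[Si](C)(C)C(C)(C)C)[C@](C)(CCC(C)(C)O)[C@@H]2CC1
F5 | step 12 | 2-{[(4aR,7S,8R,8aR)-7-{[tert-butyl(dimethyl)silyl]oxy}-8-(3-hydroxy-3-methylbutyl)-4a,8-dimethyl-1,2,4a,5,6,7,8,8a-octahydronaphthalen-3-yl]oxy}-4,4,5,5-tetramethyl-1,3,2-dioxaborolane | CC1(C)OB(OC1(C)C)OC1=C[C@]2(C)CC[C@H](O[Si](C)(C)C(C)(C)C)[C@](C)(CCC(C)(C)O)[C@@H]2CC1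
F6 | step 14 | (1R,4aR,5R,6S,8aR)-6-{[tert-butyl(dimethyl)silyl]oxy}-5-(3-hydroxy-3-methylbutyl)-5,8a-dimethyl-1-[(4,4,5,5-tetramethyl-1,3,2-dioxaborolan-2-yl)methyl]octahydronaphthalen-2(1H)-one | O=C1CC[C@H]2[C@@](C)(CCC(C)(C)O)[C@@H](O[Si](C)(C)C(C)(C)C)CC[C@@]2(C)[C@H]1CB1OC(C)(C)C(C)(C)O1
F7 | step 14 | 4-[(1R,2S,4aS,5S,8aR)-2-{[tert-butyl(dimethyl)silyl]oxy}-1,4a-dimethyl-6-methylidene-5-[(4,4,5,5-tetramethyl-1,3,2-dioxaborolan-2-yl)methyl]decahydronaphthalen-1-yl]-2-methylbutan-2-ol | C=C1CC[C@H]2[C@@](C)(CCC(C)(C)O)[C@@H](O[Si](C)(C)C(C)(C)C)CC[C@@]2(C)[C@H]1CB1OC(C)(C)C(C)(C)O1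
F8 | step 14 | methyl 6-methoxy-2-methyl-4-oxo-4H-pyran-3-carboxylate | COC(=O)c1c(C)oc(OC)cc1=O
F9 | step 14 | methyl 5-bromo-6-methoxy-2-methyl-4-oxo-4H-pyran-3-carboxylate | COC(=O)c1c(C)oc(OC)c(Br)c1=O
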